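**Retrosynthetic overview**
- Target 5 ⇒ cut the C5–O(acetate) bond: enantioselective addition of acetic acid across the C4=C5 enone bond of gingerenone A (4). This single step makes the key bond and the only stereocentre.
- 4 ⇒ tetrahydrocurcumin (1), a symmetric 1,3-diketone, by 1,3-carbonyl transposition (enol ether 2, hydride, acid). All C–C bonds are bought.
- No ring is formed: both guaiacol rings come intact with 1, and no protecting groups are used.

Assumption: tetrahydrocurcumin (bulk nutraceutical, also sold as a reagent) counts as a cheap commercial starting material.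
Assumption: the quinidine-derived amine gives the 5S adduct, assigned from memory of this catalyst family's hydroperoxide additions and not verified; if the first chiral HPLC or rotation check shows 5R, the quinine-derived pseudoenantiomer is used with nothing else changed.

**Step 1**
Reactants: 1 tetrahydrocurcumin, 1,7-bis(4-hydroxy-3-methoxyphenyl)heptane-3,5-dione
Product: 2 (E)-1,7-bis(4-hydroxy-3-methoxyphenyl)-5-methoxyhept-4-en-3-one (E major; any Z isomer is carried along)
Conditions: HC(OMe)3 (3 equiv), p-TsOH·H2O (5 mol %), MeOH, rt, 16 h; Et3N quench
Reagents that add atoms: trimethyl orthoformate, COC(OC)OC (the OCH3 group; it exchanges with the solvent methanol, CO)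
Why: Acid-catalysed ketalisation and loss of methanol turns the enolised 1,3-diketone into its vinylogous methyl ester (first half of a Stork–Danheiser transposition); the symmetric diketone gives one constitutional product, the vinylogous ester carbonyl resists further ketalisation, and the phenols are inert to MeOH/acid.

**Step 2**
Reactants: 2 (E)-1,7-bis(4-hydroxy-3-methoxyphenyl)-5-methoxyhept-4-en-3-one
Product: 4 gingerenone A, (E)-1,7-bis(4-hydroxy-3-methoxyphenyl)hept-4-en-3-one, via methoxy allylic alcohol 3 (not isolated)
Conditions: i-Bu2AlH (4 equiv), THF, −78 to −20 °C; then 1 M HCl, 0 °C to rt, 1 h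
Reagents that add atoms: none
Why: 1,2-Hydride addition to the vinylogous ester (two further equivalents are used up by the phenols) followed by acid-promoted ionisation and hydrolysis with allylic transposition (Stork–Danheiser enone synthesis) gives the thermodynamic E-enone; the carbinol centre of 3 becomes an alkene carbon, so no stereocentre is carried forward.

**Step 3**
Reactants: 4 gingerenone A
Product: 5 (5S)-5-acetoxy-1,7-bis(4-hydroxy-3-methoxyphenyl)heptan-3-one (target)
Conditions: 9-amino(9-deoxy)-epi-quinidine (20 mol %), AcOH/CH2Cl2 1:1 (about 9 M AcOH), 0.2 M in 4, −20 °C, 72 h; cold aqueous citric acid work-up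
Reagents that add atoms: acetic acid, CC(=O)O
Why: Proposed new method: catalytic enantioselective hydroacetoxylation (oxa-Michael addition of acetic acid) of an acyclic alkyl enone under iminium catalysis, in which the primary amine condenses with the C3 ketone of 4 to give an iminium acetate, the quinuclidinium N–H holds the acetate over one face, the ion pair collapses onto the Si face of C5 to form the C5–O bond and the 5S centre, and the resulting enamine is protonated by the acidic medium and hydrolysed to release 5 with the phenols as spectators; the closest known reaction type is the cinchona primary amine-catalysed oxa-Michael addition of hydroperoxides and oximes to aliphatic enones, where carboxylic acids have so far served only as co-catalysts and not as the nucleophile; low temperature and a high acetic acid concentration push the near-thermoneutral addition to the adduct side, and the amine is stripped cold so the retro-addition cannot erode the ee.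

**Compound list**
1 | tetrahydrocurcumin, 1,7-bis(4-hydroxy-3-methoxyphenyl)heptane-3,5-dione | COc1cc(CCC(=O)CC(=O)CCc2ccc(O)c(OC)c2)ccc1O | starting material
2 | (E)-1,7-bis(4-hydroxy-3-methoxyphenyl)-5-methoxyhept-4-en-3-one | COc1cc(CCC(=O)/C=C(/OC)CCc2ccc(O)c(OC)c2)ccc1O | intermediate
3 | rac-(E)-1,7-bis(4-hydroxy-3-methoxyphenyl)-5-methoxyhept-4-en-3-ol | COc1cc(CCC(O)/C=C(/OC)CCc2ccc(O)c(OC)c2)ccc1O | intermediate (not isolated)
4 | gingerenone A, (E)-1,7-bis(4-hydroxy-3-methoxyphenyl)hept-4-en-3-one | COc1cc(CCC(=O)/C=C/CCc2ccc(O)c(OC)c2)ccc1O | intermediate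
5 | (5S)-5-acetoxy-1,7-bis(4-hydroxy-3-methoxyphenyl)heptan-3-one | COc1cc(CCC(=O)C[C@H](CCc2ccc(O)c(OC)c2)OC(C)=O)ccc1O | target

**Totals**
Total step count: 3. Longest linear sequence: 3.

**Steps most likely to fail**

Step 3 (the proposed new step) is the most exposed.
- Acetate hydrogen-bonded in acetic acid is a weak nucleophile.
- The addition is close to thermoneutral: a rough estimate from enone hydration and esterification constants gives K of about 0.1 per molar at 25 °C, more favourable at −20 °C.
- The same catalyst can run the retro-addition and erode the ee, so the run must be stopped at the conversion plateau and unreacted 4 recycled.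

Fallback with known chemistry, setting out from 4 and coming back at 5:
- Amine-catalysed asymmetric hydroperoxidation of 4 (9-amino(9-deoxy)-epi-quinidine trichloroacetate salt, 10 mol %, aqueous H2O2, dioxane, 32 °C) gives the peroxyhemiketal F4 with the C5–O bond already set.
- Reduction with P(OEt)3 gives (S)-hexahydrocurcumin F5.
- Ac2O/pyridine at 0 °C gives the triacetate F6.
- NH4OAc in aqueous methanol at rt removes only the two aryl acetates by methanolysis and leaves 5.

Step 2 may give conjugate or over-reduction, or stop at the β-hydroxy ketone instead of the enone after the acid step. The fallback drops the transposition approach and sets out from 1. Controlled mono-reduction (NaBH4, 0.5 equiv, EtOH, −10 °C, separated from diol and recovered 1) gives racemic hexahydrocurcumin F3. Acid-catalysed dehydration (p-TsOH, toluene, 80 °C) then returns to the route at 4.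

Step 1 may stall or give E/Z and ketal mixtures under the acidic O-alkylation. The fallback differentiates the carbonyls through nitrogen under neutral conditions and sets out from 1. Condensation with pyrrolidine (MeOH, rt) gives the pyrrolidine enaminone F1. LiAlH4 (THF, 0 °C) reduces it to the amino allylic alcohol F2. Work-up with 1 M HCl hydrolyses this with transposition and returns to the route at 4.

**Further compounds**
F1 | step 1 | (E)-1,7-bis(4-hydroxy-3-methoxyphenyl)-5-(pyrrolidin-1-yl)hept-4-en-3-one | COc1cc(CCC(=O)/C=C(/N2CCCC2)CCc2ccc(O)c(OC)c2)ccc1O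
F2 | step 1 | rac-(E)-1,7-bis(4-hydroxy-3-methoxyphenyl)-5-(pyrrolidin-1-yl)hept-4-en-3-ol | COc1cc(CCC(O)/C=C(/N2CCCC2)CCc2ccc(O)c(OC)c2)ccc1O
F3 | step 2 | rac-5-hydroxy-1,7-bis(4-hydroxy-3-methoxyphenyl)heptan-3-one | COc1cc(CCC(=O)CC(O)CCc2ccc(O)c(OC)c2)ccc1O
F4 | step 3 | (5S)-3,5-bis[2-(4-hydroxy-3-methoxyphenyl)ethyl]-1,2-dioxolan-3-ol (both C3 epimers) | COc1cc(CCC2(O)C[C@H](CCc3ccc(O)c(OC)c3)OO2)ccc1O
F5 | step 3 | (5S)-5-hydroxy-1,7-bis(4-hydroxy-3-methoxyphenyl)heptan-3-one | COc1cc(CCC(=O)C[C@H](CCc2ccc(O)c(OC)c2)O)ccc1O
F6 | step 3 | (5S)-5-acetoxy-1,7-bis(4-acetoxy-3-methoxyphenyl)heptan-3-one | COc1cc(CCC(=O)C[C@H](CCc2ccc(OC(C)=O)c(OC)c2)OC(C)=O)ccc1OC(C)=O
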